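**Plan**
- Retrosynthesis: remove three silyl ethers; open the lactone at O1–C2 and regrow C5 into a CH=CH–CH3 group (a γ,δ-unsaturated acid); cut C3–C4 and the guaiacyl aryl–CH2 bond in one retro-step (conjugate addition/Ireland–Claisen) to an arylcopper and the 2-silyloxyacrylate of an (R,E)-allylic alcohol; acrylate to pyruvate ester, allylic alcohol to methoxyeugenol plus (R)-but-3-en-2-ol.
- Enabling feature: C3 carries O, the C2 carbonyl and the benzylic CH2, so C3/CH2 is a masked 2-oxyacrylate (α-carbon/β-carbon); the C3–C4 bond lies α,β to the C2 carboxyl and C5 is the stump of a vinyl group, which is the retron of an ester-enolate Claisen rearrangement.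
- Forward: the chain is joined acyclic (cross-metathesis, pyruvate ester, silyloxyacrylate, then aryl + acrylate + allyl unit in one operation); the lactone is the only ring formed, last but one, by oxidative cleavage, reduction and lactonisation.
- Stereochemistry: (R)-but-3-en-2-ol is the only chiral source; its carbinol centre is relayed through a chair [3,3] transition state to C4 and, via the ketene acetal geometry, to C3, and is then excised.

Key step: step 6

Remark: the lactone is numbered O1, C2 (C=O), C3 (carbinol), C4, C5; TBS = tert-butyldimethylsilyl; the assignment at C3 assumes conjugate addition through the s-cis conformer of the acrylate.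

**Step 1**
Reactants: 1 4-allyl-2,6-dimethoxyphenol
Product: 2 tert-butyl(4-allyl-2,6-dimethoxyphenoxy)dimethylsilane
Conditions: TBSCl, imidazole, DMF, rt
Reagents that add atoms: tert-butyldimethylsilyl chloride, CC(C)(C)[Si](C)(C)Cl
Why: Imidazole-promoted silyl ether formation masks the phenol so that the later organometallic and base-mediated steps are not quenched.

**Step 2**
Reactants: 2 tert-butyl(4-allyl-2,6-dimethoxyphenoxy)dimethylsilane; 3 (R)-but-3-en-2-ol
Product: 4 (2R,3E)-5-[4-(TBSO)-3,5-dimethoxyphenyl]pent-3-en-2-ol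
Conditions: Hoveyda–Grubbs II (5 mol%), 1,4-benzoquinone (10 mol%), 3 (4 equiv), CH2Cl2, 40 °C
Reagents that add atoms: none
Why: Olefin cross-metathesis between a fast-dimerising allylarene and an excess of a slow-dimerising secondary allylic alcohol should be selective for the (E)-alkene, and the carbinol centre of 3 is not touched.

**Step 3**
Reactants: 4 (2R,3E)-5-[4-(TBSO)-3,5-dimethoxyphenyl]pent-3-en-2-ol; 5 pyruvic acid
Product: 6 (2R,3E)-5-[4-(TBSO)-3,5-dimethoxyphenyl]pent-3-en-2-yl 2-oxopropanoate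
Conditions: DCC, DMAP (cat.), CH2Cl2, 0 °C → rt
Reagents that add atoms: none
Why: Steglich esterification acylates the alcohol at oxygen, so the carbinol configuration is retained.

**Step 4**
Reactants: 6 (2R,3E)-5-[4-(TBSO)-3,5-dimethoxyphenyl]pent-3-en-2-yl 2-oxopropanoate
Product: 7 (2R,3E)-5-[4-(TBSO)-3,5-dimethoxyphenyl]pent-3-en-2-yl 2-(TBSO)prop-2-enoate
Conditions: TBSOTf, Et3N, CH2Cl2, 0 °C
Reagents that add atoms: tert-butyldimethylsilyl trifluoromethanesulfonate, CC(C)(C)[Si](C)(C)OS(=O)(=O)C(F)(F)F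
Why: Soft enolisation (silyl triflate/amine) of the α-keto ester at its only enolisable position gives the silyl enol ether, which is the 2-silyloxyacrylate.

**Step 5**
Reactants: 8 4-bromo-2-methoxyphenol
Product: 9 (4-bromo-2-methoxyphenoxy)(tert-butyl)dimethylsilane
Conditions: TBSCl, imidazole, DMF, rt
Reagents that add atoms: tert-butyldimethylsilyl chloride, CC(C)(C)[Si](C)(C)Cl
Why: Phenol silylation as in step 1 makes the aryl bromide compatible with bromine–lithium exchange.

**Step 6**
Reactants: 7 (2R,3E)-5-[4-(TBSO)-3,5-dimethoxyphenyl]pent-3-en-2-yl 2-(TBSO)prop-2-enoate; 9 (4-bromo-2-methoxyphenoxy)(tert-butyl)dimethylsilane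
Product: 14 (2S,3S,4E)-2-(TBSO)-2-{[4-(TBSO)-3-methoxyphenyl]methyl}-3-{[4-(TBSO)-3,5-dimethoxyphenyl]methyl}hex-4-enoic acid, via aryllithium 10 (not isolated), via arylcopper 11 (not isolated), via silyl ketene acetal 12 (not isolated), via trimethylsilyl ester 13 (not isolated)
Conditions: 9, n-BuLi, THF, −78 °C; CuI, −78 → −40 °C; 7, Me3SiI, −78 → −30 °C; Et3N, then 50 °C; aq. NH4Cl
Reagents that add atoms: none
Why: Proposed new method: the arylcopper 11, activated by Me3SiI, should add in conjugate fashion to the CH2 terminus of the 2-silyloxyacrylate through its s-cis conformer (C=O anti to the C–OSi dipole, no chelation by the bulky silyl ether), forming the aryl–CH2 bond and the (E)-ketene acetal 12 with the new arylmethyl group syn to OSiMe3; on warming, 12 should undergo an Ireland–Claisen [3,3] rearrangement that forms the C2–C3 bond of the acid (C3–C4 of the lactone). The closest known reaction type is the organocopper/Me3SiI conjugate addition–Ireland–Claisen sequence of allyl acrylates, together with the Ireland–Claisen rearrangement of α-oxygenated allylic esters; new here are the electron-rich α-oxygenated acceptor and the fully substituted α-carbon that results. No ring is closed; the only cyclic array is the six-membered chair transition state. The quaternary carbinol centre is controlled by the ketene acetal geometry (arylmethyl pseudo-equatorial, OTBS pseudo-axial), and the neighbouring tertiary centre by the (E)-alkene (syringylmethyl pseudo-equatorial) and by the (R)-carbinol carbon, whose methyl group sits pseudo-equatorial and fixes the face of bond formation (1,3-chirality transfer); together these should give the (2S,3S) acid. The step needs 1,4-addition in preference to 1,2-addition and to SN2′ displacement of the allylic carboxylate, which the silyl-iodide-activated monoorganocopper reagent at −78 °C should secure, and a single ketene acetal geometry, which the dipole-minimised s-cis acrylate should secure.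

**Step 7**
Reactants: 14 (2S,3S,4E)-2-(TBSO)-2-{[4-(TBSO)-3-methoxyphenyl]methyl}-3-{[4-(TBSO)-3,5-dimethoxyphenyl]methyl}hex-4-enoic acid
Product: 17 (3S,4S)-3-(TBSO)-3-{[4-(TBSO)-3-methoxyphenyl]methyl}-4-{[4-(TBSO)-3,5-dimethoxyphenyl]methyl}oxolan-2-one, via aldehyde acid 15 (not isolated), via hydroxy acid 16 (not isolated)
Conditions: O3, CH2Cl2/MeOH, −78 °C (indicator end point); NaBH4, −78 → 0 °C; 1 M HCl, rt
Reagents that add atoms: ozone, [O-][O+]=O
Why: Ozonolysis of the disubstituted alkene (much more reactive than the arenes at −78 °C) with in situ borohydride reduction should give the γ-hydroxy acid, which lactonises on acidification; the quaternary centre cannot epimerise and the aldehyde is reduced cold before its α-centre can.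

**Step 8**
Reactants: 17 (3S,4S)-3-(TBSO)-3-{[4-(TBSO)-3-methoxyphenyl]methyl}-4-{[4-(TBSO)-3,5-dimethoxyphenyl]methyl}oxolan-2-one
Product: 18 (3S,4S)-3-hydroxy-3-[(4-hydroxy-3-methoxyphenyl)methyl]-4-[(4-hydroxy-3,5-dimethoxyphenyl)methyl]oxolan-2-one
Conditions: TBAF, AcOH, THF, 0 °C → rt
Reagents that add atoms: none
Why: Fluoride-mediated desilylation, buffered with acetic acid, should cleave the two aryl silyl ethers and the tertiary silyl ether without opening the lactone or touching a stereocentre.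

**Compound list**
1 | 4-allyl-2,6-dimethoxyphenol | C=CCc1cc(OC)c(O)c(OC)c1 | starting material
2 | tert-butyl(4-allyl-2,6-dimethoxyphenoxy)dimethylsilane | C=CCc1cc(OC)c(O[Si](C)(C)C(C)(C)C)c(OC)c1 | intermediate
3 | (R)-but-3-en-2-ol | C[C@@H](O)C=C | starting material
4 | (2R,3E)-5-[4-(TBSO)-3,5-dimethoxyphenyl]pent-3-en-2-ol | C[C@@H](O)/C=C/Cc1cc(OC)c(O[Si](C)(C)C(C)(C)C)c(OC)c1 | intermediate
5 | pyruvic acid | CC(=O)C(=O)O | starting material
6 | (2R,3E)-5-[4-(TBSO)-3,5-dimethoxyphenyl]pent-3-en-2-yl 2-oxopropanoate | CC(=O)C(=O)O[C@H](C)/C=C/Cc1cc(OC)c(O[Si](C)(C)C(C)(C)C)c(OC)c1 | intermediate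
7 | (2R,3E)-5-[4-(TBSO)-3,5-dimethoxyphenyl]pent-3-en-2-yl 2-(TBSO)prop-2-enoate | C=C(O[Si](C)(C)C(C)(C)C)C(=O)O[C@H](C)/C=C/Cc1cc(OC)c(O[Si](C)(C)C(C)(C)C)c(OC)c1 | intermediate
8 | 4-bromo-2-methoxyphenol | COc1cc(Br)ccc1O | starting material
9 | (4-bromo-2-methoxyphenoxy)(tert-butyl)dimethylsilane | COc1cc(Br)ccc1O[Si](C)(C)C(C)(C)C | intermediate
10 | [4-(TBSO)-3-methoxyphenyl]lithium | COc1cc([Li])ccc1O[Si](C)(C)C(C)(C)C | intermediate
11 | [4-(TBSO)-3-methoxyphenyl]copper (LiI complex) | COc1cc([Cu])ccc1O[Si](C)(C)C(C)(C)C | intermediate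
12 | (E)-O-trimethylsilyl ketene acetal of the (2R,3E)-pentenyl 3-[4-(TBSO)-3-methoxyphenyl]-2-(TBSO)propanoate (arylmethyl syn to OSiMe3) | COc1cc(C/C(O[Si](C)(C)C(C)(C)C)=C(\O[Si](C)(C)C)O[C@H](C)/C=C/Cc2cc(OC)c(O[Si](C)(C)C(C)(C)C)c(OC)c2)ccc1O[Si](C)(C)C(C)(C)C | intermediate
13 | trimethylsilyl (2S,3S,4E)-2-(TBSO)-2-{[4-(TBSO)-3-methoxyphenyl]methyl}-3-{[4-(TBSO)-3,5-dimethoxyphenyl]methyl}hex-4-enoate | COc1cc(C[C@@](O[Si](C)(C)C(C)(C)C)(C(=O)O[Si](C)(C)C)[C@@H](Cc2cc(OC)c(O[Si](C)(C)C(C)(C)C)c(OC)c2)/C=C/C)ccc1O[Si](C)(C)C(C)(C)C | intermediate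
14 | (2S,3S,4E)-2-(TBSO)-2-{[4-(TBSO)-3-methoxyphenyl]methyl}-3-{[4-(TBSO)-3,5-dimethoxyphenyl]methyl}hex-4-enoic acid | COc1cc(C[C@@](O[Si](C)(C)C(C)(C)C)(C(=O)O)[C@@H](Cc2cc(OC)c(O[Si](C)(C)C(C)(C)C)c(OC)c2)/C=C/C)ccc1O[Si](C)(C)C(C)(C)C | intermediate
15 | (2S,3R)-2-(TBSO)-2-{[4-(TBSO)-3-methoxyphenyl]methyl}-3-{[4-(TBSO)-3,5-dimethoxyphenyl]methyl}-4-oxobutanoic acid | COc1cc(C[C@@](O[Si](C)(C)C(C)(C)C)(C(=O)O)[C@@H](Cc2cc(OC)c(O[Si](C)(C)C(C)(C)C)c(OC)c2)C=O)ccc1O[Si](C)(C)C(C)(C)C | intermediate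
16 | (2S,3S)-2-(TBSO)-2-{[4-(TBSO)-3-methoxyphenyl]methyl}-3-{[4-(TBSO)-3,5-dimethoxyphenyl]methyl}-4-hydroxybutanoic acid | COc1cc(C[C@@](O[Si](C)(C)C(C)(C)C)(C(=O)O)[C@@H](Cc2cc(OC)c(O[Si](C)(C)C(C)(C)C)c(OC)c2)CO)ccc1O[Si](C)(C)C(C)(C)C | intermediate
17 | (3S,4S)-3-(TBSO)-3-{[4-(TBSO)-3-methoxyphenyl]methyl}-4-{[4-(TBSO)-3,5-dimethoxyphenyl]methyl}oxolan-2-one | COc1cc(C[C@@]2(O[Si](C)(C)C(C)(C)C)C(=O)OC[C@@H]2Cc2cc(OC)c(O[Si](C)(C)C(C)(C)C)c(OC)c2)ccc1O[Si](C)(C)C(C)(C)C | intermediate
18 | (3S,4S)-3-hydroxy-3-[(4-hydroxy-3-methoxyphenyl)methyl]-4-[(4-hydroxy-3,5-dimethoxyphenyl)methyl]oxolan-2-one | COc1cc(C[C@@]2(O)C(=O)OC[C@@H]2Cc2cc(OC)c(O)c(OC)c2)ccc1O | target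

**Step count**
Total steps: 8. Longest linear sequence: 7 (steps 1, 2, 3, 4, 6, 7, 8).

**Steps most likely to fail**

Step 6. The electron-rich 2-silyloxyacrylate may take up the arylcopper too slowly, so that 1,2-addition or SN2′ displacement of the allylic carboxylate competes. Addition through the s-trans conformer would also erode the ketene acetal geometry and with it the selectivity at the quaternary centre. The fallback uses known chemistry, sets out from 4 and from 10 (made from 9), and returns at 17. Compound 4 is esterified (DCC, DMAP) with commercial (tert-butyldimethylsilyloxy)acetic acid to glycolate ester F1. A classical Ireland–Claisen rearrangement (LDA, TMSCl, THF, −78 °C → rt) through the same chair with equatorial methyl should give hexenoic acid F2, with the β-centre set by chirality transfer and the α-centre of no consequence. Oxidative cleavage, NaBH4 and acid as in step 7 should then give α-silyloxy lactone F3. Separately, 10 is quenched with paraformaldehyde to benzylic alcohol F4, which an Appel reaction (CBr4, PPh3) converts into benzylic bromide F5. The lithium enolate of F3 (LDA, THF, −78 °C) is alkylated with F5 on the face anti to the C4 benzyl group, which should give 17 directly. This sets the quaternary centre under substrate control and gives up the cascade.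

Step 2. The allylic double bond may migrate into conjugation with the arene (ruthenium hydride), and E-selectivity may be incomplete, which would lower the diastereomeric purity after the rearrangement. The fallback sets out from 2 and returns at 4. Lemieux–Johnson cleavage of 2 (OsO4 cat., NaIO4, 2,6-lutidine, dioxane/H2O) gives arylacetaldehyde F6. Wittig olefination with the stabilised ylide 1-(triphenylphosphoranylidene)propan-2-one (toluene, rt to 50 °C, neutral, E-selective) gives enone F7. Corey–Bakshi–Shibata reduction ((S)-Me-CBS, catecholborane, −78 °C) should give the (R)-alcohol 4; the sense follows that of aryl methyl ketones, with the alkenyl group as the large substituent.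

Step 7. Ozone may attack the electron-rich aryl silyl ethers (over-oxidation), and the α-centre of the intermediate aldehyde may epimerise if reduction lags. The fallback sets out from 14 and returns at 17. Compound 14 is converted into methyl ester F8 (TMSCHN2, MeOH/toluene). Osmium-catalysed dihydroxylation with periodate scission (OsO4 cat., NaIO4, 2,6-lutidine, dioxane/H2O), an oxidant that does not attack arenes, gives aldehyde ester F9. Reduction with NaBH4 at −20 °C should be followed by closure of the γ-hydroxy ester to 17 with loss of methanol, with a trace of acid if needed.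

**Further compounds**
F1 | step 6 | (2R,3E)-5-[4-(TBSO)-3,5-dimethoxyphenyl]pent-3-en-2-yl 2-(TBSO)acetate | CC(C)(C)[Si](C)(C)OCC(=O)O[C@H](C)/C=C/Cc1cc(OC)c(O[Si](C)(C)C(C)(C)C)c(OC)c1
F2 | step 6 | (3S,4E)-2-(TBSO)-3-{[4-(TBSO)-3,5-dimethoxyphenyl]methyl}hex-4-enoic acid (C2 unassigned) | C/C=C/[C@H](Cc1cc(OC)c(O[Si](C)(C)C(C)(C)C)c(OC)c1)C(O[Si](C)(C)C(C)(C)C)C(=O)O
F3 | step 6 | (4S)-3-(TBSO)-4-{[4-(TBSO)-3,5-dimethoxyphenyl]methyl}oxolan-2-one (C3 unassigned) | CC(C)(C)[Si](C)(C)OC1C(=O)OC[C@@H]1Cc1cc(OC)c(O[Si](C)(C)C(C)(C)C)c(OC)c1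
F4 | step 6 | [4-(TBSO)-3-methoxyphenyl]methanol | COc1cc(CO)ccc1O[Si](C)(C)C(C)(C)C
F5 | step 6 | [4-(bromomethyl)-2-methoxyphenoxy](tert-butyl)dimethylsilane | COc1cc(CBr)ccc1O[Si](C)(C)C(C)(C)C
F6 | step 2 | 2-[4-(TBSO)-3,5-dimethoxyphenyl]acetaldehyde | O=CCc1cc(OC)c(O[Si](C)(C)C(C)(C)C)c(OC)c1
F7 | step 2 | (3E)-5-[4-(TBSO)-3,5-dimethoxyphenyl]pent-3-en-2-one | CC(=O)/C=C/Cc1cc(OC)c(O[Si](C)(C)C(C)(C)C)c(OC)c1
F8 | step 7 | methyl (2S,3S,4E)-2-(TBSO)-2-{[4-(TBSO)-3-methoxyphenyl]methyl}-3-{[4-(TBSO)-3,5-dimethoxyphenyl]methyl}hex-4-enoate | COc1cc(C[C@@](O[Si](C)(C)C(C)(C)C)(C(=O)OC)[C@@H](Cc2cc(OC)c(O[Si](C)(C)C(C)(C)C)c(OC)c2)/C=C/C)ccc1O[Si](C)(C)C(C)(C)C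
F9 | step 7 | methyl (2S,3R)-2-(TBSO)-2-{[4-(TBSO)-3-methoxyphenyl]methyl}-3-{[4-(TBSO)-3,5-dimethoxyphenyl]methyl}-4-oxobutanoate | COc1cc(C[C@@](O[Si](C)(C)C(C)(C)C)(C(=O)OC)[C@@H](Cc2cc(OC)c(O[Si](C)(C)C(C)(C)C)c(OC)c2)C=O)ccc1O[Si](C)(C)C(C)(C)C
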